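**Retrosynthetic overview**

1. Ring labels: A is the 2,6-dihydroxybenzoyl ring ending chain 1; B is the catechol ring of the biaryl (B1 chain 1, B2 biaryl bond, B4 and B5 OH); C is the acylresorcinol ring (C1 biaryl bond, C2 OH, C3 acyl, C4 OH); D is the catechol ring ending chain 2.
2. Feature used: the C2 hydroxyl of ring C is ortho to the C1–B2 bond and faces the first carbon of chain 1 on B1, so a temporary O–CH link between them makes ring B part of a 6H-benzo[c]chromene.
3. Giganteone A ⇐ BBr3 demethylation ⇐ hydrogenolysis of the O–CH bridge ⇐ oxidation of two C–B bonds ⇐ 8,9-diboryl benzochromene 25 ⇐ cobalt-catalysed [2+2+2] of ring C diyne 23 with diborylacetylene 24.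
4. 23 ⇐ Mitsunobu coupling of phenol 13 (from 2-bromo-5-methoxyphenol by Sonogashira coupling and ortho-lithiation/acylation with chain 2 amide 6) with propargylic alcohol 21 (from azelaic half-ester chloride 2, lithiated 1,3-dimethoxybenzene and ethynylmagnesium bromide).
5. Ring order: rings A, C and D are bought; the temporary pyran ring and ring B are closed together in step 15; the pyran ring is opened again in step 17.

Key step: step 15

Remark: the carbinol carbon made in step 12 is carried as the racemate, because step 17 turns it into a CH2 group; the target has no stereocentre.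

**Route**

Step 1
Reactants: 1 azelaic acid monomethyl ester
Product: 2 methyl 9-chloro-9-oxononanoate
Conditions: (COCl)2, DMF (cat.), CH2Cl2, 0 °C → rt; concentrate
Reagents that add atoms: oxalyl chloride, ClC(=O)C(=O)Cl
Why: Acid chloride formation through the chloroiminium (Vilsmeier-type) activation of the free acid should be clean, and the methyl ester is untouched.

Step 2
Reactants: 2 methyl 9-chloro-9-oxononanoate; 3 veratrole (1,2-dimethoxybenzene)
Product: 4 methyl 9-(3,4-dimethoxyphenyl)-9-oxononanoate
Conditions: AlCl3 (2.2 equiv), CH2Cl2, 0 °C → rt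
Reagents that add atoms: none
Why: Friedel–Crafts acylation of veratrole should occur para to one methoxy group, and the acylium ion from 2 reacts faster than the ester.

Step 3
Reactants: 4 methyl 9-(3,4-dimethoxyphenyl)-9-oxononanoate
Product: 5 methyl 9-(3,4-dimethoxyphenyl)nonanoate
Conditions: Et3SiH (2.5 equiv), TFA, rt
Reagents that add atoms: none
Why: Ionic hydrogenation should reduce the electron-rich, conjugated aryl ketone to CH2 through the para-methoxy-stabilised benzylic cation, while the ester is inert.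

Step 4
Reactants: 5 methyl 9-(3,4-dimethoxyphenyl)nonanoate
Product: 6 9-(3,4-dimethoxyphenyl)-N-methoxy-N-methylnonanamide
Conditions: MeNH(OMe)·HCl, i-PrMgCl, THF, −20 → 0 °C
Reagents that add atoms: N,O-dimethylhydroxylamine hydrochloride, Cl.CNOC
Why: Aminolysis of the ester by the magnesium amide of N,O-dimethylhydroxylamine is the standard one-step entry to a Weinreb amide.

Step 5
Reactants: 7 2-bromo-5-methoxyphenol
Product: 8 1-bromo-4-methoxy-2-(methoxymethoxy)benzene
Conditions: MOMCl, i-Pr2NEt, CH2Cl2, 0 °C → rt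
Reagents that add atoms: chloromethyl methyl ether, COCCl
Why: O-alkylation to the MOM ether; this phenol already has the future C2 oxygen distinct from the C4 methyl ether and the bromine at C1, so no selective demethylation between two ortho-acyl methoxy groups is needed later.

Step 6
Reactants: 8 1-bromo-4-methoxy-2-(methoxymethoxy)benzene; 9 (triisopropylsilyl)acetylene
Product: 10 {[4-methoxy-2-(methoxymethoxy)phenyl]ethynyl}triisopropylsilane
Conditions: PdCl2(PhCN)2 (3 mol %), P(t-Bu)3·HBF4 (6 mol %), CuI (2 mol %), i-Pr2NH, dioxane, rt → 45 °C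
Reagents that add atoms: none
Why: Sonogashira coupling with a bulky electron-rich phosphine should handle the electron-rich aryl bromide, and the protected phenol cannot close onto the alkyne to a benzofuran.

Step 7
Reactants: 10 {[4-methoxy-2-(methoxymethoxy)phenyl]ethynyl}triisopropylsilane; 6 9-(3,4-dimethoxyphenyl)-N-methoxy-N-methylnonanamide
Product: 12 9-(3,4-dimethoxyphenyl)-1-[6-methoxy-2-(methoxymethoxy)-3-[(triisopropylsilyl)ethynyl]phenyl]nonan-1-one, via ring C aryllithium 11 (not isolated)
Conditions: n-BuLi, THF, 0 °C; then 6, −78 → 0 °C; aq NH4Cl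
Reagents that add atoms: none
Why: Directed ortho-metalation should remove the proton between the OMOM and OMe groups, and the aryllithium adds once to the amide (Weinreb ketone synthesis) because the chelated tetrahedral adduct holds until the quench; the triisopropylsilyl alkyne tolerates n-BuLi.

Step 8
Reactants: 12 the MOM-protected ring C ketone
Product: 13 9-(3,4-dimethoxyphenyl)-1-[2-hydroxy-6-methoxy-3-[(triisopropylsilyl)ethynyl]phenyl]nonan-1-one
Conditions: conc. HCl (cat.), MeOH/THF, 45 °C
Reagents that add atoms: none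
Why: Acid-catalysed acetal exchange removes the MOM group and frees only the C2 hydroxyl; the methyl ethers, the ketone and the silyl alkyne are stable to dilute acid.

Step 9
Reactants: 14 1,3-dimethoxybenzene; 2 methyl 9-chloro-9-oxononanoate
Product: 17 methyl 9-(2,6-dimethoxyphenyl)-9-oxononanoate, via 2,6-dimethoxyphenyllithium 15 (not isolated), via 2,6-dimethoxyphenylzinc chloride 16 (not isolated)
Conditions: n-BuLi, THF, 0 °C → rt; ZnCl2, 0 °C; then 2, Pd(PPh3)4 (5 mol %), THF, 0 °C → rt
Reagents that add atoms: none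
Why: Ortho-lithiation between the two methoxy groups, transmetalation to zinc and Negishi acylation under zerovalent palladium should give the hindered ketone; the arylzinc does not attack the methyl ester.

Step 10
Reactants: 17 methyl 9-(2,6-dimethoxyphenyl)-9-oxononanoate
Product: 18 1-(2,6-dimethoxyphenyl)nonane-1,9-diol (racemic)
Conditions: LiAlH4, THF, 0 °C → rt; aq NaOH work-up
Reagents that add atoms: none
Why: Hydride reduction of ester and ketone together avoids a chemoselective partial reduction of the ester; the carbinol centre forms without control and is removed in step 11.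

Step 11
Reactants: 18 1-(2,6-dimethoxyphenyl)nonane-1,9-diol
Product: 19 9-(2,6-dimethoxyphenyl)-9-oxononanal
Conditions: Dess–Martin periodinane (2.5 equiv), NaHCO3, CH2Cl2, rt
Reagents that add atoms: none
Why: Dess–Martin oxidation should convert the primary alcohol to the aldehyde and the benzylic alcohol to the ketone without over-oxidation.

Step 12
Reactants: 19 9-(2,6-dimethoxyphenyl)-9-oxononanal; 20 ethynylmagnesium bromide
Product: 21 1-(2,6-dimethoxyphenyl)-9-hydroxyundec-10-yn-1-one (racemic)
Conditions: 20 (1.2 equiv), THF, −78 → −20 °C; aq NH4Cl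
Reagents that add atoms: none
Why: Grignard alkynylation should be selective for the aldehyde, because the ketone is shielded by two ortho methoxy groups and twisted out of conjugation; the new carbinol centre forms as the racemate, which is all that is needed.

Step 13
Reactants: 13 the ring C phenol; 21 the propargylic alcohol
Product: 22 1-(2,6-dimethoxyphenyl)-9-{2-[9-(3,4-dimethoxyphenyl)nonanoyl]-3-methoxy-6-[(triisopropylsilyl)ethynyl]phenoxy}undec-10-yn-1-one (racemic)
Conditions: PPh3, DIAD, THF, 0 °C → rt
Reagents that add atoms: none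
Why: Mitsunobu etherification: the acidic ortho-acyl phenol displaces the oxyphosphonium group of the secondary propargylic alcohol with inversion, which is of no consequence for a racemic centre that is later erased.

Step 14
Reactants: 22 the silylated ether
Product: 23 1-(2,6-dimethoxyphenyl)-9-{2-[9-(3,4-dimethoxyphenyl)nonanoyl]-6-ethynyl-3-methoxyphenoxy}undec-10-yn-1-one (racemic), the ring C diyne
Conditions: TBAF, AcOH (1:1), THF, 0 °C → rt
Reagents that add atoms: none
Why: Fluoride desilylation frees the aryl alkyne only after the phenol is etherified, so a free 2-ethynylphenol that could cyclise to a benzofuran never exists; the acetic acid buffer guards the propargylic ether against base-induced isomerisation.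

Step 15
Reactants: 23 the ring C diyne; 24 bis(pinacolatoboryl)acetylene
Product: 25 9-(3,4-dimethoxyphenyl)-1-{6-[8-(2,6-dimethoxyphenyl)-8-oxooctyl]-3-methoxy-8,9-bis(4,4,5,5-tetramethyl-1,3,2-dioxaborolan-2-yl)-6H-benzo[c]chromen-4-yl}nonan-1-one (racemic)
Conditions: 24 (4 equiv), CpCo(CO)2 (20 mol %), degassed PhMe, reflux, hν (tungsten lamp); 23 added by syringe pump over 10 h
Reagents that add atoms: none
Why: Loss of CO from CpCo(CO)2 under light and heat gives a CpCo fragment (monovalent cobalt) that binds the two tethered alkynes of 23 and couples them oxidatively to a cobaltacyclopentadiene, which forms B1–B2 and so closes the six-membered pyran ring (O, bridge CH, B1, B2, C1, C2) by intramolecular alkyne–alkyne coupling; insertion of 24 and reductive elimination then form B3–B4 and B5–B6 and close ring B as an arene in a formal [4+2] closure of the metallacycle. The closest known reaction type is the cobalt-catalysed [2+2+2] cocyclisation of α,ω-diynes with hindered monoalkynes such as bis(trimethylsilyl)acetylene and alkynylboronates, which has also been run on propargyl ethers of 2-ethynylphenols to give 6H-benzo[c]chromenes. No stereocentre is created; the bridge carbon keeps the racemic configuration from step 12 until step 17 turns it into CH2. The step needs cross-cyclotrimerisation to win over self-oligomerisation of the diyne, which is secured by slow addition of 23 into an excess of 24, an alkyne too hindered to trimerise with itself. Regiochemistry needs no control, since the tether fixes B1 next to B2, 24 is symmetrical and its two boron atoms land on B4 and B5 where the catechol oxygens belong. The aryl ketones, methyl ethers and C–B bonds should be inert to the cobalt catalyst.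

Step 16
Reactants: 25 the diboryl benzochromene
Product: 26 9-(3,4-dimethoxyphenyl)-1-{6-[8-(2,6-dimethoxyphenyl)-8-oxooctyl]-8,9-dihydroxy-3-methoxy-6H-benzo[c]chromen-4-yl}nonan-1-one (racemic)
Conditions: NaBO3·4H2O (6 equiv), THF/H2O, rt, Ar; aq NH4Cl/Na2S2O3
Reagents that add atoms: sodium perborate (used as the tetrahydrate), [Na+].[O-]OB=O
Why: Oxidation of aryl boronates by peroxoborate proceeds by 1,2-shift of the aryl group from boron to oxygen, so both C–B bonds should become C–OH with retention of position; the alkoxy-flanked ketones are not Dakin substrates under these mild conditions.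

Step 17
Reactants: 26 the benzochromene catechol
Product: 27 9-(3,4-dimethoxyphenyl)-1-{2'-[9-(2,6-dimethoxyphenyl)-9-oxononyl]-2,4',5'-trihydroxy-4-methoxybiphenyl-3-yl}nonan-1-one
Conditions: H2 (1–3 atm), 10 % Pd/C, EtOAc/AcOH (20:1), rt
Reagents that add atoms: none
Why: Hydrogenolysis of a benzylic aryl ether: the bridge C–O bond is benzylic to ring B and para to the B4 hydroxyl, so it should be cleaved to the C2 phenol and a CH2 group (the stereocentre disappears), while the two ketones are each flanked by two ortho oxygens and twisted out of conjugation and are therefore not activated as benzylic carbonyls.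

Step 18
Reactants: 27 the pentamethyl ether of giganteone A
Product: 28 giganteone A
Conditions: BBr3 (12 equiv), CH2Cl2, −78 °C → rt; then H2O, 0 °C, under Ar
Reagents that add atoms: none
Why: Lewis acid demethylation with BBr3 should cleave all five aryl methyl ethers by bromide attack on the boron-complexed methyl groups, and aryl ketones, the biaryl bond and free phenols withstand the reagent.

**Compound list**

1 | azelaic acid monomethyl ester | COC(=O)CCCCCCCC(=O)O | starting material
2 | methyl 9-chloro-9-oxononanoate | COC(=O)CCCCCCCC(Cl)=O | intermediate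
3 | veratrole (1,2-dimethoxybenzene) | COc1ccccc1OC | starting material
4 | methyl 9-(3,4-dimethoxyphenyl)-9-oxononanoate | COC(=O)CCCCCCCC(=O)c1ccc(OC)c(OC)c1 | intermediate
5 | methyl 9-(3,4-dimethoxyphenyl)nonanoate | COC(=O)CCCCCCCCc1ccc(OC)c(OC)c1 | intermediate
6 | 9-(3,4-dimethoxyphenyl)-N-methoxy-N-methylnonanamide | CON(C)C(=O)CCCCCCCCc1ccc(OC)c(OC)c1 | intermediate
7 | 2-bromo-5-methoxyphenol | COc1ccc(Br)c(O)c1 | starting material
8 | 1-bromo-4-methoxy-2-(methoxymethoxy)benzene | COCOc1cc(OC)ccc1Br | intermediate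
9 | (triisopropylsilyl)acetylene | C#C[Si](C(C)C)(C(C)C)C(C)C | starting material
10 | {[4-methoxy-2-(methoxymethoxy)phenyl]ethynyl}triisopropylsilane | COCOc1cc(OC)ccc1C#C[Si](C(C)C)(C(C)C)C(C)C | intermediate
11 | [6-methoxy-2-(methoxymethoxy)-3-[(triisopropylsilyl)ethynyl]phenyl]lithium | COCOc1c([Li])c(OC)ccc1C#C[Si](C(C)C)(C(C)C)C(C)C | intermediate
12 | 9-(3,4-dimethoxyphenyl)-1-[6-methoxy-2-(methoxymethoxy)-3-[(triisopropylsilyl)ethynyl]phenyl]nonan-1-one | COCOc1c(C#C[Si](C(C)C)(C(C)C)C(C)C)ccc(OC)c1C(=O)CCCCCCCCc1ccc(OC)c(OC)c1 | intermediate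
13 | 9-(3,4-dimethoxyphenyl)-1-[2-hydroxy-6-methoxy-3-[(triisopropylsilyl)ethynyl]phenyl]nonan-1-one | Oc1c(C#C[Si](C(C)C)(C(C)C)C(C)C)ccc(OC)c1C(=O)CCCCCCCCc1ccc(OC)c(OC)c1 | intermediate
14 | 1,3-dimethoxybenzene | COc1cccc(OC)c1 | starting material
15 | 2,6-dimethoxyphenyllithium | COc1cccc(OC)c1[Li] | intermediate
16 | 2,6-dimethoxyphenylzinc chloride | COc1cccc(OC)c1[Zn]Cl | intermediate
17 | methyl 9-(2,6-dimethoxyphenyl)-9-oxononanoate | COC(=O)CCCCCCCC(=O)c1c(OC)cccc1OC | intermediate
18 | 1-(2,6-dimethoxyphenyl)nonane-1,9-diol (racemic) | OCCCCCCCCC(O)c1c(OC)cccc1OC | intermediate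
19 | 9-(2,6-dimethoxyphenyl)-9-oxononanal | O=CCCCCCCCC(=O)c1c(OC)cccc1OC | intermediate
20 | ethynylmagnesium bromide | C#C[Mg]Br | starting material
21 | 1-(2,6-dimethoxyphenyl)-9-hydroxyundec-10-yn-1-one (racemic) | C#CC(O)CCCCCCCC(=O)c1c(OC)cccc1OC | intermediate
22 | 1-(2,6-dimethoxyphenyl)-9-{2-[9-(3,4-dimethoxyphenyl)nonanoyl]-3-methoxy-6-[(triisopropylsilyl)ethynyl]phenoxy}undec-10-yn-1-one (racemic) | COc1ccc(C#C[Si](C(C)C)(C(C)C)C(C)C)c(OC(C#C)CCCCCCCC(=O)c2c(OC)cccc2OC)c1C(=O)CCCCCCCCc1ccc(OC)c(OC)c1 | intermediate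
23 | 1-(2,6-dimethoxyphenyl)-9-{2-[9-(3,4-dimethoxyphenyl)nonanoyl]-6-ethynyl-3-methoxyphenoxy}undec-10-yn-1-one (racemic) | C#Cc1ccc(OC)c(C(=O)CCCCCCCCc2ccc(OC)c(OC)c2)c1OC(C#C)CCCCCCCC(=O)c1c(OC)cccc1OC | intermediate
24 | bis(pinacolatoboryl)acetylene | CC1(C)OB(C#CB2OC(C)(C)C(C)(C)O2)OC1(C)C | starting material
25 | 9-(3,4-dimethoxyphenyl)-1-{6-[8-(2,6-dimethoxyphenyl)-8-oxooctyl]-3-methoxy-8,9-bis(4,4,5,5-tetramethyl-1,3,2-dioxaborolan-2-yl)-6H-benzo[c]chromen-4-yl}nonan-1-one (racemic) | COc1ccc2c(c1C(=O)CCCCCCCCc1ccc(OC)c(OC)c1)OC(CCCCCCCC(=O)c1c(OC)cccc1OC)c1cc(B3OC(C)(C)C(C)(C)O3)c(B3OC(C)(C)C(C)(C)O3)cc1-2 | intermediate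
26 | 9-(3,4-dimethoxyphenyl)-1-{6-[8-(2,6-dimethoxyphenyl)-8-oxooctyl]-8,9-dihydroxy-3-methoxy-6H-benzo[c]chromen-4-yl}nonan-1-one (racemic) | COc1ccc2c(c1C(=O)CCCCCCCCc1ccc(OC)c(OC)c1)OC(CCCCCCCC(=O)c1c(OC)cccc1OC)c1cc(O)c(O)cc1-2 | intermediate
27 | 9-(3,4-dimethoxyphenyl)-1-{2'-[9-(2,6-dimethoxyphenyl)-9-oxononyl]-2,4',5'-trihydroxy-4-methoxybiphenyl-3-yl}nonan-1-one | COc1ccc(-c2cc(O)c(O)cc2CCCCCCCCC(=O)c2c(OC)cccc2OC)c(O)c1C(=O)CCCCCCCCc1ccc(OC)c(OC)c1 | intermediate
28 | giganteone A | O=C(CCCCCCCCc1cc(O)c(O)cc1-c1ccc(O)c(C(=O)CCCCCCCCc2ccc(O)c(O)c2)c1O)c1c(O)cccc1O | target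

**Step count**

Total: 18 steps. Longest linear sequence: 12 steps (1, 2, 3, 4, 7, 8, 13, 14, 15, 16, 17, 18).

**Steps most likely to fail**

Step 15. The hindered diborylacetylene may be taken up too slowly by the cobaltacycle, so that the diyne oligomerises with itself, or C–B bonds may be lost by protodeboronation at reflux. The fallback keeps the ether bridge but makes the biaryl bond by palladium-catalysed intramolecular direct arylation, with ring B brought in preformed. It sets out from 14, 6 and 19 and comes back to the route at 28.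
- 2,6-Dimethoxyphenyllithium 15 (from 14 and n-BuLi) is added to amide 6 to give 9-(3,4-dimethoxyphenyl)-1-(2,6-dimethoxyphenyl)nonan-1-one F1.
- BCl3 (CH2Cl2, −78 → 0 °C) removes one of the two equivalent ortho methyl groups by chelation to the carbonyl and gives 9-(3,4-dimethoxyphenyl)-1-(2-hydroxy-6-methoxyphenyl)nonan-1-one F2.
- Iodine–magnesium exchange on commercial 1-bromo-2-iodo-4,5-dimethoxybenzene (i-PrMgCl·LiCl, THF, −20 °C) gives (2-bromo-4,5-dimethoxyphenyl)magnesium chloride F3, which adds to the aldehyde of 19 to give the racemic benzylic alcohol 9-(2-bromo-4,5-dimethoxyphenyl)-1-(2,6-dimethoxyphenyl)-9-hydroxynonan-1-one F4.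
- Mitsunobu coupling of F2 with F4 (PPh3, DIAD) gives the aryl benzyl ether F5.
- Pd(OAc)2, PCy3·HBF4 and K2CO3 in DMA at 130 °C close the pyran ring by C–H arylation at C1 of ring C, the only position ortho to the ether oxygen, and give the 8,9-dimethoxy-6H-benzo[c]chromene F6.
- Hydrogenolysis (H2, Pd/C) opens the bridge to the heptamethyl ether of giganteone A F7, and BBr3 then gives 28.

Step 17. The cyclic benzylic C–O bond is held near the plane of ring B and may resist cleavage on the palladium surface, and longer exposure would start to reduce the aryl ketones. The fallback opens the bridge by elimination and then saturates an alkene. It sets out from 26 and comes back at 27.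
- Warming 26 with K2CO3 in degassed DMF (60–80 °C) lets the B4 phenoxide expel the ring C aryloxide to a para-quinone methide. This tautomerises by loss of a proton from the neighbouring CH2 to the ring-opened (E)-alkenyl catechol F8.
- Brief hydrogenation (H2, Pd/C, EtOAc, rt) reduces only the styrene C=C and gives 27.

Step 13. The hydrogen-bonded phenol with two ortho substituents may attack the crowded oxyphosphonium intermediate too slowly, so that elimination or alkylation of the hydrazide takes over. The fallback replaces the redox condensation by a Williamson etherification of a preformed sulfonate. It sets out from 21 and comes back at 22.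
- MsCl and Et3N in CH2Cl2 at 0 °C convert 21 into the propargylic methanesulfonate F9.
- The caesium phenoxide of 13 (Cs2CO3, DMF, rt → 40 °C) displaces the sulfonate at the activated propargylic carbon and gives 22.

**Further compounds**

F1 | step 15 | 9-(3,4-dimethoxyphenyl)-1-(2,6-dimethoxyphenyl)nonan-1-one | COc1cccc(OC)c1C(=O)CCCCCCCCc1ccc(OC)c(OC)c1
F2 | step 15 | 9-(3,4-dimethoxyphenyl)-1-(2-hydroxy-6-methoxyphenyl)nonan-1-one | COc1cccc(O)c1C(=O)CCCCCCCCc1ccc(OC)c(OC)c1
F3 | step 15 | (2-bromo-4,5-dimethoxyphenyl)magnesium chloride | COc1cc(Br)c([Mg]Cl)cc1OC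
F4 | step 15 | 9-(2-bromo-4,5-dimethoxyphenyl)-1-(2,6-dimethoxyphenyl)-9-hydroxynonan-1-one (racemic) | COc1cc(Br)c(C(O)CCCCCCCC(=O)c2c(OC)cccc2OC)cc1OC
F5 | step 15 | 9-(2-bromo-4,5-dimethoxyphenyl)-1-(2,6-dimethoxyphenyl)-9-{2-[9-(3,4-dimethoxyphenyl)nonanoyl]-3-methoxyphenoxy}nonan-1-one (racemic) | COc1cccc(OC(CCCCCCCC(=O)c2c(OC)cccc2OC)c2cc(OC)c(OC)cc2Br)c1C(=O)CCCCCCCCc1ccc(OC)c(OC)c1
F6 | step 15 | 9-(3,4-dimethoxyphenyl)-1-{6-[8-(2,6-dimethoxyphenyl)-8-oxooctyl]-3,8,9-trimethoxy-6H-benzo[c]chromen-4-yl}nonan-1-one (racemic) | COc1ccc2c(c1C(=O)CCCCCCCCc1ccc(OC)c(OC)c1)OC(CCCCCCCC(=O)c1c(OC)cccc1OC)c1cc(OC)c(OC)cc1-2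
F7 | step 15 | 9-(3,4-dimethoxyphenyl)-1-{2'-[9-(2,6-dimethoxyphenyl)-9-oxononyl]-2-hydroxy-4,4',5'-trimethoxybiphenyl-3-yl}nonan-1-one | COc1ccc(-c2cc(OC)c(OC)cc2CCCCCCCCC(=O)c2c(OC)cccc2OC)c(O)c1C(=O)CCCCCCCCc1ccc(OC)c(OC)c1
F8 | step 17 | (E)-9-{2-[3-[9-(3,4-dimethoxyphenyl)nonanoyl]-2-hydroxy-4-methoxyphenyl]-4,5-dihydroxyphenyl}-1-(2,6-dimethoxyphenyl)non-8-en-1-one | COc1ccc(-c2cc(O)c(O)cc2/C=C/CCCCCCC(=O)c2c(OC)cccc2OC)c(O)c1C(=O)CCCCCCCCc1ccc(OC)c(OC)c1
F9 | step 13 | 11-(2,6-dimethoxyphenyl)-11-oxoundec-1-yn-3-yl methanesulfonate (racemic) | C#CC(OS(C)(=O)=O)CCCCCCCC(=O)c1c(OC)cccc1OC
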